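Time is the first number to test, then temperature, then the charges; for each, ask how far the share of target in target plus isomer of the product would move if that number were off.

| flask | substrate | coupling partner | temperature | remark | time |
|---|---|---|---|---|---|
| Monday's | 0.20 M | 0.16 M | 25 °C | run made earlier |  |
| Friday's | 0.28 M | 0.16 M | 40 °C | run made earlier |  |
| Wednesday's | 0.44 M | 0.16 M | 25 °C | run made earlier |  |
| Thursday's | 0.20 M | 0.080 M | 40 °C | run made earlier |  |
| east | 0.20 M (fed, over 20 min) | 0.160 M | 40 °C | all else is in the flask from the start; the feed brings no volume worth counting | 50 min |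
| south-west | 0.20 M | 0.160 M (in portions, 3, over 20 min) | 40 °C | first portion at the start, last at 20 min | 50 min |
| north-west | 0.20 M | 0.160 M | 40 °C | everything together at the start | 50 min |
| south-east | 0.20 M (fed, over 20 min) | 0.160 M |  | the addition at 10 °C, then warmed to 40 °C; the feed brings no volume worth counting | 50 min |

| run | time / min | target / % | isomer of the product / % | substrate / % |
|---|---|---|---|---|
| Monday's | 4.00 | 16.0 | 6.0 | 40.3 |
| Monday's | 12.0 | 13.9 | 9.9 | 9.8 |
| Monday's | 20.0 | 14.6 | 9.6 | 6.2 |
| Monday's | 30.0 | 13.8 | 10.5 | 1.2 |
| Monday's | 50.0 | 12.7 | 12.5 | 0 |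
| Monday's | 60.0 | 14.9 | 12.2 | 0 |
| Friday's | 6.00 | 6.5 | 7.4 | 2.9 |
| Friday's | 12.0 | 6.5 | 7.2 | 1.1 |
| Friday's | 20.0 | 7.5 | 7.3 | 0.6 |
| Friday's | 25.0 | 6.3 | 10.3 | 0 |
| Friday's | 30.0 | 6.1 | 10.1 | 0 |
| Friday's | 40.0 | 6.7 | 8.3 | 0 |
| Wednesday's | 5.00 | 6.9 | 4.5 | 29.6 |
| Wednesday's | 15.0 | 3.5 | 4.6 | 12.7 |
| Wednesday's | 30.0 | 2.2 | 6.5 | 6.3 |
| Wednesday's | 40.0 | 2.0 | 8.2 | 2.8 |
| Wednesday's | 60.0 | 2.2 | 7.3 | 3.3 |
| Wednesday's | 80.0 | 1.2 | 5.8 | 1.7 |
| Thursday's | 4.00 | 5.3 | 5.7 | 23.2 |
| Thursday's | 10.0 | 3.2 | 7.2 | 10.9 |
| Thursday's | 20.0 | 1.5 | 5.9 | 3.7 |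
| Thursday's | 30.0 | 0.6 | 4.7 | 3.1 |
| Thursday's | 40.0 | 1.8 | 7.9 | 1.2 |

(standard deviation of a reading: 1 percentage point)

1. the flask with the highest share of target in target plus isomer of the product ("all alike" if they lie within 1.5 percentage points) (east / south-west / north-west / south-east / all alike)
2. share of target in target plus isomer of the product at the end, east
3. share of target in target plus isomer of the product at the end, south-west
4. share of target in target plus isomer of the product at the end, north-west
5. share of target in target plus isomer of the product at the end, south-east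

- percentages count the substrate that a species holds: one homo dimer or side product counts as two
- the numbers in the tables scatter by 1 percentage point (one standard deviation)
- reactions considered so far: substrate + coupling partner -> target; substrate + coupling partner -> isomer of the product; 2 substrate -> homo dimer; substrate + target -> side product

Follow one molecule of target. On the card it has one way out, meeting substrate and becoming side product, while the isomer of the product has none. Monday's run reads substrate at 0 % at 50.0 min, with target at 12.7 % there and 14.9 % at 60.0 min. Friday's run, at 40 °C, reads substrate 0 % already at 25.0 min, earlier than the 50 min asked. So the time is not a number to worry over.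

The number to know well is the charge ratio, [substrate]/[coupling partner] as charged, here 1.25, and the runs below show what it is worth. Late shares, read from the last readings:

Monday, 25 °C: ratio 1.25, share 52.8 %

Friday, 40 °C: ratio 1.75, share 40.0 %

Thursday, 40 °C: ratio 2.50, share 16.0 %

Wednesday, 25 °C: ratio 2.75, share 20.6 %

Wednesday and Thursday, at ratios 2.75 and 2.50 and at different temperatures, read 4.6 percentage points apart, less than the 32 points between Monday and Wednesday, both at 25 °C. So in these readings the temperature moves the share less than the ratio does.

East, south-west, north-west and south-east share Monday's ratio, and no earlier run was dosed. My own reckoning is therefore 52.8 % for each, with no order among them.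

The forecast differs, naming south-east with 41 % for east, 31 % for south-west, 44 % for north-west and 53 % for south-east. Its ground: “Cold addition makes product at better selectivity with little side reaction”.

The flasks give 54.5 % for east, 49.9 % for south-west, 60.1 % for north-west and 56.5 % for south-east, so the best is north-west.

    substrate + coupling partner → target (k = 0.0572 M⁻¹ s⁻¹, Ea = 71.0 kJ mol⁻¹)
    substrate + coupling partner → isomer of the product (k = 0.0124 M⁻¹ s⁻¹, Ea = 64.0 kJ mol⁻¹)
    2 substrate → homo dimer (k = 0.00971 M⁻¹ s⁻¹, Ea = 58.0 kJ mol⁻¹)
    substrate + target → side product (k = 0.132 M⁻¹ s⁻¹, Ea = 67.0 kJ mol⁻¹)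
    (constants at 40 °C)

At ratio 1.25, north-west ends at 60.1 % against my 52.8 %, and the ratio, equal across the flasks, does not give their spread of 10 points. Its neighbour with 0.27 M of coupling partner has ratio 0.741 and share 70.9 %. North-west has come to rest: at 25.0 min substrate stands at 0 % and target at 14.8 %, as at 50.0 min. At ten times the time, 500 min, target is still 14.8 %, coupling partner 31.1 %, and the share 60.1 %.

(The data are simulated from invented constants; the scatter is artificial.)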